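## Retrosynthetic overview

1. Locants follow azulene numbering and are kept for all intermediates. The cyclopentane is C-1 (CH2), C-2 (CHOH), C-3 (CMe2), C-3a (C–OH) and C-8a (CH). The cycloheptanone is C-3a, C-4, C-5, C-6 (CHMe), C-7 (quaternary), C-8 (C=O) and C-8a.
2. Enabling feature: in the cyclopentane, C-3a (tertiary carbinol), C-3 (gem-dimethyl) and C-2 (secondary carbinol) stand in a row, and C-3a is β to the C-8 ketone. C-3a is therefore a latent ketone of a cycloheptane-1,3-dione, C-3 a latent tertiary radical, and the C-2 oxygen that of a latent trisubstituted epoxide.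
3. Key disconnection C-3/C-3a: reductive epoxide–ketone radical cyclisation of the monocyclic dione epoxide 18. It joins two fully substituted carbons, frees both hydroxyls and sets C-3a. C-8a is then settled by equilibration.
4. Second disconnection C-1/C-8a: reductive Knoevenagel alkylation of dione 13 with the C5 epoxy aldehyde 16. Together with the key step this is a formal (3+2) annulation. Dione 13 comes from 2-methylcyclohexenone by conjugate addition/allylation, one-carbon ring expansion, conversion of allyl to butenolide, and β-oxygenation.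
5. Ring order: the purchased six-membered ring is expanded to the seven-membered ring (step 4), then the butenolide closes (steps 6–7), and the cyclopentane closes last (step 13).

Key step: step 13

Assumption: the phosphoramidite ligand in step 1 is taken to induce in the same sense for 2-methylcyclohex-2-enone as for cyclohex-2-enone. If the sense is opposite, the mirror-image ligand is used.

## Route

Step 1
Reactants: 1 2-methylcyclohex-2-en-1-one
Product: 3 (2S,3R)-2,3-dimethyl-2-(prop-2-en-1-yl)cyclohexan-1-one, via methylzinc enolate 2 (not isolated)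
Conditions: Me2Zn, Cu(OTf)2 (2 mol %), (R)-BINOL-derived phosphoramidite of bis[(S)-1-phenylethyl]amine (4 mol %), toluene, −30 °C; then allyl acetate, Pd(PPh3)4 (4 mol %), 0 °C to rt
Reagents that add atoms: dimethylzinc, C[Zn]C; allyl acetate, CC(=O)OCC=C
Why: Copper-catalysed asymmetric conjugate addition sets C-6 through the ligand, and Tsuji–Trost-type allylation of the zinc enolate by zerovalent palladium should occur anti to the new C-6 methyl group, which sets the quaternary C-7 with the two methyl groups cis.

Step 2
Reactants: 3 (2S,3R)-2,3-dimethyl-2-(prop-2-en-1-yl)cyclohexan-1-one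
Product: 4 {[(5R,6S)-5,6-dimethyl-6-(prop-2-en-1-yl)cyclohex-1-en-1-yl]oxy}trimethylsilane
Conditions: TMSOTf, Et3N, CH2Cl2, 0 °C
Reagents that add atoms: trimethylsilyl trifluoromethanesulfonate, C[Si](C)(C)OS(=O)(=O)C(F)(F)F
Why: Soft enolisation/O-silylation can give only this enol ether because the other α-carbon is quaternary, and no stereocentre is touched.

Step 3
Reactants: 4 silyl enol ether
Product: 5 1-(trimethylsilyloxy)bicyclo[4.1.0]heptane that carries the C-6 methyl, C-7 methyl and C-7 allyl groups (configuration of the two cyclopropane ring-fusion carbons left open)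
Conditions: Et2Zn, CH2I2, Et2O, 0 °C
Reagents that add atoms: diiodomethane, ICI
Why: In this Simmons–Smith cyclopropanation the electron-rich enol ether should react much faster than the monosubstituted allyl alkene, and the two new ring-fusion centres disappear in step 4, so they need no control.

Step 4
Reactants: 5 siloxycyclopropane
Product: 7 (6R,7S)-6,7-dimethyl-7-(prop-2-en-1-yl)cyclohept-2-en-1-one, via 3-chlorocycloheptanone 6 (not isolated)
Conditions: FeCl3, DMF, 0 °C to rt; then NaOAc, MeOH, reflux
Reagents that add atoms: iron trichloride, Cl[Fe](Cl)Cl (chlorine of 6 only, lost again)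
Why: In this oxidative ring expansion of a siloxycyclopropane, one-electron oxidation cleaves the internal cyclopropane bond to the secondary C-3a radical, which takes up chlorine, and E1cB loss of HCl gives the cycloheptenone without touching C-6 or C-7.

Step 5
Reactants: 7 (6R,7S)-6,7-dimethyl-7-(prop-2-en-1-yl)cyclohept-2-en-1-one
Product: 8 4-[(1S,2R)-1,2-dimethyl-7-oxocyclohept-5-en-1-yl]butanal
Conditions: Rh(acac)(CO)2 (1 mol %), BIPHEPHOS (3 mol %), CO/H2 (1:1, 10 bar), toluene, 60 °C
Reagents that add atoms: carbon monoxide, [C-]#[O+]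
Why: Linear-selective rhodium-catalysed hydroformylation takes only the monosubstituted alkene, while the conjugated ring alkene is far less reactive.

Step 6
Reactants: 8 4-[(1S,2R)-1,2-dimethyl-7-oxocyclohept-5-en-1-yl]butanal
Product: 9 4-{2-[(1S,2R)-1,2-dimethyl-7-oxocyclohept-5-en-1-yl]ethyl}-5-hydroxyfuran-2(5H)-one (both lactol epimers)
Conditions: glyoxylic acid monohydrate, morpholine hydrochloride, dioxane/H2O, reflux
Reagents that add atoms: glyoxylic acid monohydrate, OC(O)C(=O)O
Why: Amine-mediated aldol condensation of the aldehyde α-carbon with glyoxylic acid, followed by lactol closure, builds the β-substituted γ-hydroxybutenolide ring, and its lactol centre is removed in step 7.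

Step 7
Reactants: 9 γ-hydroxybutenolide
Product: 10 4-{2-[(1S,2R)-1,2-dimethyl-7-oxocyclohept-5-en-1-yl]ethyl}furan-2(5H)-one
Conditions: NaBH4 (limiting), MeOH/THF, −10 °C; then 1 M HCl to pH 3
Reagents that add atoms: none
Why: Borohydride reduction of the ring-opened formyl carboxylate followed by acid lactonisation should outrun reduction of the conjugated ketone, which is shielded by the quaternary C-7.

Step 8
Reactants: 10 butenolide enone
Product: 12 4-{2-[(1S,2R)-5-hydroxy-1,2-dimethyl-7-oxocycloheptyl]ethyl}furan-2(5H)-one (carbinol epimers), via β-boryl ketone 11 (not isolated)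
Conditions: B2pin2, CuCl (5 mol %), Xantphos (5 mol %), NaOtBu (10 mol %), MeOH (2 equiv), THF, rt; then NaBO3·4H2O, THF/H2O, rt
Reagents that add atoms: sodium perborate (hydroxyl oxygen), [Na+].[Na+].O[B-]1(O)OO[B-](O)(O)OO1; bis(pinacolato)diboron (boron of 11 only), CC1(C)OB(OC1(C)C)B1OC(C)(C)C(C)(C)O1
Why: Copper-catalysed conjugate borylation and C–B oxidation amount to hydration of the enone, the β-monosubstituted enone should react before the β,β-disubstituted butenolide, and the new carbinol centre is erased in step 9.

Step 9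
Reactants: 12 β-hydroxy ketone
Product: 13 (4S,5R)-4,5-dimethyl-4-[2-(5-oxo-2,5-dihydrofuran-3-yl)ethyl]cycloheptane-1,3-dione
Conditions: Dess–Martin periodinane, NaHCO3, CH2Cl2, 0 °C to rt
Reagents that add atoms: none
Why: Dess–Martin oxidation turns β-hydroxy ketones into 1,3-diketones under neutral conditions that leave the butenolide alone.

Step 10
Reactants: 14 3-methylbut-2-en-1-ol
Product: 15 [(2R)-3,3-dimethyloxiran-2-yl]methanol
Conditions: Ti(OiPr)4 (5 mol %), D-(−)-diisopropyl tartrate (7 mol %), tBuOOH, 4 Å molecular sieves, CH2Cl2, −20 °C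
Reagents that add atoms: tert-butyl hydroperoxide, CC(C)(C)OO
Why: In this Sharpless asymmetric epoxidation the D-(−)-tartrate ligand directs oxygen to the alkene face that gives the (R)-epoxide, and this centre becomes C-2 of the target.

Step 11
Reactants: 15 [(2R)-3,3-dimethyloxiran-2-yl]methanol
Product: 16 (2S)-3,3-dimethyloxirane-2-carbaldehyde (same spatial arrangement; the descriptor changes by priority only)
Conditions: TEMPO (10 mol %), PhI(OAc)2, CH2Cl2, 0 °C to rt; washed solution used directly
Reagents that add atoms: none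
Why: TEMPO-catalysed (oxoammonium) oxidation of the primary alcohol is mild enough for the epoxide, whose stereocentre resists enolisation because that would place an sp2 carbon in the three-membered ring.

Step 12
Reactants: 13 (4S,5R)-4,5-dimethyl-4-[2-(5-oxo-2,5-dihydrofuran-3-yl)ethyl]cycloheptane-1,3-dione; 16 (2S)-3,3-dimethyloxirane-2-carbaldehyde
Product: 18 (4S,5R)-2-{[(2R)-3,3-dimethyloxiran-2-yl]methyl}-4,5-dimethyl-4-[2-(5-oxo-2,5-dihydrofuran-3-yl)ethyl]cycloheptane-1,3-dione (C-8a stereolabile), via alkylidene dione 17 (not isolated)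
Conditions: L-proline (20 mol %), Hantzsch ester (1.1 equiv), CH2Cl2, rt; filtration through neutral alumina
Reagents that add atoms: none
Why: Organocatalytic three-component reductive alkylation (Knoevenagel condensation, then Hantzsch-ester transfer hydrogenation of the alkylidene dione) gives C-alkylation only under near-neutral conditions and leaves the epoxide centre untouched.

Step 13
Reactants: 18 dione epoxide
Product: 20 (2R,3aS,6R,7S,8aR)-2,3a-dihydroxy-3,3,6,7-tetramethyl-7-[2-(5-oxo-2,5-dihydrofuran-3-yl)ethyl]perhydroazulen-8-one (cis-fused ketol), via bis-titanium alkoxide 19 (not isolated)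
Conditions: Cp2TiCl2 (2.5 equiv), Mn dust, degassed THF, rt (green Cp2TiCl); slow addition of 18 (0.01 M); then aq. NaH2PO4
Reagents that add atoms: none
Why: Cp2TiCl (trivalent titanium) gives one electron to the epoxide, whose C-3–O bond breaks toward the tertiary C-3 radical while C-2 keeps its oxygen and configuration; this nucleophilic radical adds to the titanium-bound C-3a carbonyl, a second Cp2TiCl reduces the oxygen radical at once and so makes the otherwise reversible addition final, and hydrolysis of 19 frees both hydroxyls. The closest known reaction type is the titanocene-chloride-mediated reductive cyclisation of epoxy ketones to cyclopentane-1,3-diols. The one ring that closes, the cyclopentane C-1/C-2/C-3/C-3a/C-8a, closes in the 5-exo-trig mode on C=O through the C-3–C-3a bond between two fully substituted carbons. C-8a of 18 lies between two carbonyl groups and is stereolabile, so both epimers feed the reaction (Curtin–Hammett), and the three-atom tether should reach the carbonyl carbon only from the face that carries C-1, which gives the cis-fused ketol. In this late, product-like transition state the bulky titanoxy group on C-2 should take the convex face, which also receives the C-3a oxygen, so C-2 (fixed in step 10) sets C-3a with the two oxygens cis, and the axial C-7 methyl group on the opposite face of the seven-membered ring supports the same approach. The step needs attack at the C-3a ketone and not at C-8, which the quaternary C-7 next to C-8 secures (attack there would line up three contiguous fully substituted carbons), and it needs an untouched butenolide, which Cp2TiCl does not reduce and the radical cannot reach through a small ring.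

Step 14
Reactants: 20 cis-fused ketol
Product: 21 (2R,3aS,6R,7S,8aS)-2,3a-dihydroxy-3,3,6,7-tetramethyl-7-[2-(5-oxo-2,5-dihydrofuran-3-yl)ethyl]perhydroazulen-8-one (target)
Conditions: DBU (0.5 equiv), toluene, 40 °C
Reagents that add atoms: none
Why: Base-mediated epimerisation through the C-8/C-8a enolate (thermodynamic control) should favour the trans-fused ketol, because both five-ring bonds become equatorial on the seven-membered ring, C-3 turns anti to the C-8 acyl carbon, and only this epimer allows the C-3a–OH···O=C-8 hydrogen bond, which counts fully in toluene.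

## Compound list

1 | 2-methylcyclohex-2-en-1-one | CC1=CCCCC1=O | starting material
2 | methylzinc enolate of (3R)-2,3-dimethylcyclohexanone | C[C@@H]1CCCC(O[Zn]C)=C1C | intermediate
3 | (2S,3R)-2,3-dimethyl-2-(prop-2-en-1-yl)cyclohexan-1-one | C[C@@H]1CCCC(=O)[C@@]1(C)CC=C | intermediate
4 | {[(5R,6S)-5,6-dimethyl-6-(prop-2-en-1-yl)cyclohex-1-en-1-yl]oxy}trimethylsilane | C[C@@H]1CCC=C(O[Si](C)(C)C)[C@@]1(C)CC=C | intermediate
5 | siloxycyclopropane (1-trimethylsilyloxybicyclo[4.1.0]heptane derivative) | C[C@@H]1CCC2CC2(O[Si](C)(C)C)[C@@]1(C)CC=C | intermediate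
6 | (2S,3R)-6-chloro-2,3-dimethyl-2-(prop-2-en-1-yl)cycloheptan-1-one (chloride epimers) | C[C@@H]1CCC(Cl)CC(=O)[C@@]1(C)CC=C | intermediate
7 | (6R,7S)-6,7-dimethyl-7-(prop-2-en-1-yl)cyclohept-2-en-1-one | C[C@@H]1CCC=CC(=O)[C@@]1(C)CC=C | intermediate
8 | 4-[(1S,2R)-1,2-dimethyl-7-oxocyclohept-5-en-1-yl]butanal | C[C@@H]1CCC=CC(=O)[C@@]1(C)CCCC=O | intermediate
9 | 4-{2-[(1S,2R)-1,2-dimethyl-7-oxocyclohept-5-en-1-yl]ethyl}-5-hydroxyfuran-2(5H)-one | C[C@@H]1CCC=CC(=O)[C@@]1(C)CCC1=CC(=O)OC1O | intermediate
10 | 4-{2-[(1S,2R)-1,2-dimethyl-7-oxocyclohept-5-en-1-yl]ethyl}furan-2(5H)-one | C[C@@H]1CCC=CC(=O)[C@@]1(C)CCC1=CC(=O)OC1 | intermediate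
11 | β-(pinacolboryl) ketone from 10 | C[C@@H]1CCC(B2OC(C)(C)C(C)(C)O2)CC(=O)[C@@]1(C)CCC1=CC(=O)OC1 | intermediate
12 | 4-{2-[(1S,2R)-5-hydroxy-1,2-dimethyl-7-oxocycloheptyl]ethyl}furan-2(5H)-one | C[C@@H]1CCC(O)CC(=O)[C@@]1(C)CCC1=CC(=O)OC1 | intermediate
13 | (4S,5R)-4,5-dimethyl-4-[2-(5-oxo-2,5-dihydrofuran-3-yl)ethyl]cycloheptane-1,3-dione | C[C@@H]1CCC(=O)CC(=O)[C@@]1(C)CCC1=CC(=O)OC1 | intermediate
14 | 3-methylbut-2-en-1-ol | CC(C)=CCO | starting material
15 | [(2R)-3,3-dimethyloxiran-2-yl]methanol | OC[C@@H]1C(C)(C)O1 | intermediate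
16 | (2S)-3,3-dimethyloxirane-2-carbaldehyde | O=C[C@@H]1C(C)(C)O1 | intermediate
17 | 2-{[(2R)-3,3-dimethyloxiran-2-yl]methylidene} derivative of 13 | C[C@@H]1CCC(=O)C(=C[C@@H]2C(C)(C)O2)C(=O)[C@@]1(C)CCC1=CC(=O)OC1 | intermediate
18 | (4S,5R)-2-{[(2R)-3,3-dimethyloxiran-2-yl]methyl}-4,5-dimethyl-4-[2-(5-oxo-2,5-dihydrofuran-3-yl)ethyl]cycloheptane-1,3-dione | C[C@@H]1CCC(=O)C(C[C@@H]2C(C)(C)O2)C(=O)[C@@]1(C)CCC1=CC(=O)OC1 | intermediate
19 | bis(chlorotitanocene) 2,3a-dialkoxide of 20 | C[C@@H]1CC[C@]2([O-])[C@@H](C[C@@H]([O-])C2(C)C)C(=O)[C@@]1(C)CCC1=CC(=O)OC1.[Ti+4].[Ti+4].[Cl-].[Cl-].c1cc[cH-]c1.c1cc[cH-]c1.c1cc[cH-]c1.c1cc[cH-]c1 | intermediate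
20 | (2R,3aS,6R,7S,8aR) cis-fused ketol | C[C@@H]1CC[C@]2(O)[C@@H](C[C@@H](O)C2(C)C)C(=O)[C@@]1(C)CCC1=CC(=O)OC1 | intermediate
21 | (2R,3aS,6R,7S,8aS)-2,3a-dihydroxy-3,3,6,7-tetramethyl-7-[2-(5-oxo-2,5-dihydrofuran-3-yl)ethyl]perhydroazulen-8-one | C[C@@H]1CC[C@]2(O)[C@H](C[C@@H](O)C2(C)C)C(=O)[C@@]1(C)CCC1=CC(=O)OC1 | target

## Step count and risks

Total step count: 14. Longest linear sequence: 12 (steps 1–9 and 12–14, from 1).

**Step 13.** The tertiary C-3 radical may lose a hydrogen atom to a second Cp2TiCl faster than it adds to the hindered ketone. The large titanoxy group on C-2 may also erode the facial selectivity at C-3a.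
- The fallback sets out from 18. The same reagent then delivers the allylic alcohol (4S,5R)-2-[(2R)-2-hydroxy-3-methylbut-3-en-1-yl]-4,5-dimethyl-4-[2-(5-oxo-2,5-dihydrofuran-3-yl)ethyl]cycloheptane-1,3-dione F1.
- F1 is collected and cyclised by a different radical entry, the hydrogen-atom-transfer-initiated cyclisation of alkene-tethered ketones (Fe(acac)3, PhSiH3, EtOH, 60 °C).
- Hydrogen-atom transfer to the terminal CH2 regenerates the C-3 radical next to a small free hydroxyl, which can hydrogen-bond to the C-3a carbonyl.
- The fallback comes back to the route at 20.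

**Step 12.** The enol oxygen of the freshly formed 2-alkyl dione may open the epoxide (5-exo attack at C-2), or the amine catalyst may consume the epoxy aldehyde.
- The fallback sets out from 13. Tsuji–Trost allylation under neutral conditions (methyl 3-methylbut-2-en-1-yl carbonate, Pd(PPh3)4, THF, rt) should give (4S,5R)-4,5-dimethyl-2-(3-methylbut-2-en-1-yl)-4-[2-(5-oxo-2,5-dihydrofuran-3-yl)ethyl]cycloheptane-1,3-dione F2.
- The C-2 oxygen is then introduced by Shi epoxidation. The conditions are the D-fructose-derived ketone, KHSO5 (as 2KHSO5·KHSO4·K2SO4) and NaHCO3 buffer at about pH 8, in MeCN/aqueous Na2EDTA at 0 °C.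
- The fallback comes back to the route at 18.

**Step 14.** Deprotonation at C-8a may be slow because the C–H bond of the cis-fused ketol is poorly aligned with the carbonyl π system. Loss of water across C-3a/C-8a would then take over.
- The fallback sets out from 20 and corrects the centre by C–C cleavage and re-formation instead of proton exchange.
- Mg(OMe)2 in THF/MeOH (rt to 40 °C) should trigger retro-aldol opening to (2S,3R,8R)-8-hydroxy-2,3,7,7-tetramethyl-2-[2-(5-oxo-2,5-dihydrofuran-3-yl)ethyl]cyclodecane-1,6-dione F3.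
- F3 then recloses by transannular aldol addition, the classical behaviour of cyclodecane-1,6-diones, under thermodynamic control.
- Magnesium can bind the C-2, C-3a and C-8 oxygens on one face only in the target isomer.
- The fallback comes back to the route at 21.

Further compounds
F1 | step 13 | (4S,5R)-2-[(2R)-2-hydroxy-3-methylbut-3-en-1-yl]-4,5-dimethyl-4-[2-(5-oxo-2,5-dihydrofuran-3-yl)ethyl]cycloheptane-1,3-dione | C[C@@H]1CCC(=O)C(C[C@@H](O)C(C)=C)C(=O)[C@@]1(C)CCC1=CC(=O)OC1
F2 | step 12 | (4S,5R)-4,5-dimethyl-2-(3-methylbut-2-en-1-yl)-4-[2-(5-oxo-2,5-dihydrofuran-3-yl)ethyl]cycloheptane-1,3-dione | C[C@@H]1CCC(=O)C(CC=C(C)C)C(=O)[C@@]1(C)CCC1=CC(=O)OC1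
F3 | step 14 | (2S,3R,8R)-8-hydroxy-2,3,7,7-tetramethyl-2-[2-(5-oxo-2,5-dihydrofuran-3-yl)ethyl]cyclodecane-1,6-dione | C[C@@H]1CCC(=O)C(C)(C)[C@H](O)CCC(=O)[C@@]1(C)CCC1=CC(=O)OC1
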